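Ring C of the upper, 3-deoxy flavan is taken apart at C3–C4 and O1–C2. The feature used is that the benzylic carbon C4, which bears two aryl groups, sits on ring A ortho to the phenolic ring oxygen: the chain C4–C4a–C8a–O1 is that of an o-quinone methide. In one operation a chiral acid generates this quinone methide from an o-hydroxybenzhydrol and adds ethyl vinyl ether across it, which closes ring C, fixes C4 and leaves an acetal at C2 for trans-selective arylation. The benzhydrol links a 3,4-bis(benzyloxy)-2-hydroxyphenyl ring (future ring A) to C6 of the enantiopure lower (2R,3R,4R)-flavan-3,4-diol, carried as benzyl and silyl ethers.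

Key step: step 11

Assumption: the antipode used for each chiral catalyst (bisphosphine in step 4, phosphoric acid in step 11) is taken to be the one that delivers the configuration drawn; its sense is to be confirmed on a small scale.

Design remarks:
- The lower unit is made enantioselectively (step 4), and its all-cis diol comes from a contra-steric cis-hydroxylation (step 7). An all-cis hydrogenation of a flavonol would give a racemate and would strip the benzyl ethers and the bromide.
- Bromine is introduced para to the free phenol at the acetophenone stage, where the regiochemistry is unambiguous.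
- The lower diol is carried as its bis-TBS ether, not as a ketal. A ketal would ionise under TMSOTf in step 12 and would need acid for removal, and acid epimerises the benzylic C4 carbinol that lies para to the C7 oxygen.
- The aldehyde partner is used as its sodium phenolate, which saves a silylation and a desilylation.

Step 1
Reactants: 1 2',3',4'-trihydroxyacetophenone (gallacetophenone)
Product: 2 1-[3,4-bis(benzyloxy)-2-hydroxyphenyl]ethan-1-one
Conditions: BnBr (2.1 equiv), K2CO3 (2.2 equiv), DMF, 25 °C
Reagents that add atoms: benzyl bromide, BrCc1ccccc1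
Why: Williamson etherification; the 2-hydroxyl is held in a hydrogen bond to the acetyl carbonyl and is the least nucleophilic, so two equivalents of halide should alkylate O-4 and O-3 only.

Step 2
Reactants: 2 1-[3,4-bis(benzyloxy)-2-hydroxyphenyl]ethan-1-one
Product: 3 1-[3,4-bis(benzyloxy)-5-bromo-2-hydroxyphenyl]ethan-1-one
Conditions: NBS (1.05 equiv), MeCN, 0 °C
Reagents that add atoms: N-bromosuccinimide, O=C1CCC(=O)N1Br
Why: Electrophilic aromatic bromination should go para to the free phenol (C5), the only other open position being ortho to the acyl group and deactivated; this carbon becomes C6 of the lower flavan.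

Step 3
Reactants: 3 1-[3,4-bis(benzyloxy)-5-bromo-2-hydroxyphenyl]ethan-1-one
Product: 5 7,8-bis(benzyloxy)-6-bromo-4H-chromen-4-one, via enaminone 4 (not isolated)
Conditions: Me2NCH(OMe)2, toluene, 100 °C; then 2 M HCl, CH2Cl2, 40 °C
Reagents that add atoms: N,N-dimethylformamide dimethyl acetal, COC(OC)N(C)C
Why: Enaminone condensation at the methyl ketone followed by acid-promoted intramolecular oxa-Michael addition and loss of dimethylamine is the standard chromone annulation of 2-hydroxyacetophenones.

Step 4
Reactants: 5 7,8-bis(benzyloxy)-6-bromo-4H-chromen-4-one; 6 [4-(benzyloxy)phenyl]boronic acid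
Product: 7 (2S)-7,8-bis(benzyloxy)-2-[4-(benzyloxy)phenyl]-6-bromochroman-4-one
Conditions: [Rh(OH)(cod)]2 (1.5 mol%), MeO-F12-BIPHEP (3.3 mol%, antipode giving 2S), toluene/H2O (20:1), 25 °C
Reagents that add atoms: none
Why: Rhodium-catalysed asymmetric 1,4-addition of an arylboronic acid to the chromone (Hayashi–Miyaura reaction): the aryl-rhodium species on the chiral bisphosphine adds to one enone face and so sets C2 (S), while the aryl bromide and the benzyl ethers are inert to it.

Step 5
Reactants: 7 (2S)-7,8-bis(benzyloxy)-2-[4-(benzyloxy)phenyl]-6-bromochroman-4-one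
Product: 8 (2S,4S)-7,8-bis(benzyloxy)-2-[4-(benzyloxy)phenyl]-6-bromochroman-4-ol (2,4-cis)
Conditions: NaBH4, THF/MeOH (1:1), 0 °C
Reagents that add atoms: none
Why: Borohydride reduction of the ketone; axial hydride delivery should give the 2,4-cis alcohol, although either epimer would serve because C4 becomes trigonal in step 6.

Step 6
Reactants: 8 (2S,4S)-7,8-bis(benzyloxy)-2-[4-(benzyloxy)phenyl]-6-bromochroman-4-ol
Product: 9 (2S)-7,8-bis(benzyloxy)-2-[4-(benzyloxy)phenyl]-6-bromo-2H-chromene
Conditions: Burgess reagent [methyl N-(triethylammoniosulfonyl)carbamate] (1.5 equiv), THF, 50 °C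
Reagents that add atoms: none
Why: Burgess dehydration (syn elimination of the sulfamate ester toward C3) forms the styrenyl alkene under neutral conditions, which avoid acid-induced disproportionation and opening of the C2–O1 bond, so C2 keeps its configuration.

Step 7
Reactants: 9 (2S)-7,8-bis(benzyloxy)-2-[4-(benzyloxy)phenyl]-6-bromo-2H-chromene
Product: 12 (2R,3R,4R)-7,8-bis(benzyloxy)-2-[4-(benzyloxy)phenyl]-6-bromochroman-3,4-diol (2,3-cis-3,4-cis), via trans-iodo acetate 10 (not isolated), via cis-hydroxy acetate 11 (not isolated)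
Conditions: I2 (1.05 equiv), AgOAc (2.2 equiv), AcOH/H2O (25:1), 20 then 60 °C; then K2CO3 (cat.), MeOH, 20 °C
Reagents that add atoms: silver acetate, CC(=O)[O-].[Ag+]
Why: Woodward cis-hydroxylation: iodonium forms on the alkene face away from the C2 aryl group, acetate opens it at benzylic C4, the neighbouring acetoxy group then displaces iodide at C3 with inversion to a cis-fused dioxolan-2-ylium ion on the aryl face, and hydrolysis plus methanolysis should give the all-cis diol, on the face that osmium tetroxide would not reach.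

Step 8
Reactants: 12 (2R,3R,4R)-7,8-bis(benzyloxy)-2-[4-(benzyloxy)phenyl]-6-bromochroman-3,4-diol
Product: 13 3,4-bis-O-(tert-butyldimethylsilyl) ether of 12 (all-cis 6-bromide)
Conditions: TBSOTf (3 equiv), 2,6-lutidine (4 equiv), CH2Cl2, 0 to 25 °C
Reagents that add atoms: tert-butyldimethylsilyl trifluoromethanesulfonate, CC(C)(C)[Si](C)(C)OS(=O)(=O)C(F)(F)F
Why: Silyl triflate silylation of both secondary alcohols; the bis-silyl ether withstands butyllithium and the Brønsted acid of step 11, is far less prone to ionise under TMSOTf than a ketal, and leaves with fluoride, so the benzylic C4–O bond is never exposed to protic acid.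

Step 9
Reactants: 14 2,3,4-trihydroxybenzaldehyde
Product: 15 3,4-bis(benzyloxy)-2-hydroxybenzaldehyde
Conditions: BnBr (2.05 equiv), K2CO3 (2.1 equiv), DMF, 25 °C
Reagents that add atoms: benzyl bromide, BrCc1ccccc1
Why: Williamson etherification; as in step 1 the hydroxyl ortho to the carbonyl is hydrogen-bonded and should stay free.

Step 10
Reactants: 13 3,4-bis-O-(tert-butyldimethylsilyl) ether of 12; 15 3,4-bis(benzyloxy)-2-hydroxybenzaldehyde
Product: 18 [3,4-bis(benzyloxy)-2-hydroxyphenyl][7,8-bis(benzyloxy)-2-(4-benzyloxyphenyl)-3,4-bis(tert-butyldimethylsilyloxy)chroman-6-yl]methanol (lower unit all-cis as in 12; both carbinol epimers), via aryllithium 16 (not isolated), via sodium phenolate 17 (not isolated)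
Conditions: 13, n-BuLi (1.05 equiv), THF, –78 °C; 15, NaH (1.05 equiv), THF, 0 °C; mix at –78 °C, to 0 °C; H2O (neutral work-up)
Reagents that add atoms: none
Why: Bromine–lithium exchange is faster than any deprotonation at –78 °C, and the aryllithium adds to the formyl group of the preformed phenolate (1,2-addition to an aldehyde), which cannot quench it; the new carbinol centre forms without control and is erased in step 11.

Step 11
Reactants: 18 the o-hydroxybenzhydrol; 19 ethyl vinyl ether
Product: 21 7,8-bis(benzyloxy)-2-ethoxy-4-[7,8-bis(benzyloxy)-2-(4-benzyloxyphenyl)-3,4-bis(tert-butyldimethylsilyloxy)chroman-6-yl]chroman (C4 as in the target; 2,4-cis acetal drawn), via o-quinone methide 20 (not isolated)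
Conditions: (R)-TRIP [3,3'-bis(2,4,6-triisopropylphenyl)-1,1'-binaphthyl-2,2'-diyl hydrogen phosphate] (10 mol%), 19 (5 equiv), 4 Å MS, toluene, –20 to 0 °C
Reagents that add atoms: none
Why: The phosphoric acid protonates the benzylic hydroxyl of 18, water leaves, and the (E)-o-quinone methide 20 stays hydrogen-bonded to the phosphate through its carbonyl oxygen; the enol ether then adds across this oxa-diene in a concerted but asynchronous inverse-electron-demand hetero-Diels–Alder reaction, its CH2 terminus bonding to the methide carbon (C4) slightly ahead of O1–C2 bond formation. The closest known reaction type is the chiral-phosphoric-acid-catalysed [4+2] cycloaddition of o-quinone methides, made in situ from o-hydroxybenzhydrols, with enol ethers or enamides. Ring C of the upper unit, a six-membered pyran, is closed by this intermolecular cycloaddition, which forms C3–C4 and O1–C2 together. C4 is set by the chiral phosphate, which shields one face of the bound quinone methide (the lower-unit stereocentres are too far away to give a useful bias), while acetal carbon C2 follows the endo preference and does not matter because it is ionised in step 12. The step needs one quinone methide and one regiochemistry: only the upper ring has a free hydroxyl ortho to the carbinol carbon, every other oxygen being a benzyl or silyl ether, and the polarity of the partners (nucleophilic terminal carbon of the enol ether, electrophilic methide carbon) allows only the 2-ethoxy-4-aryl orientation.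

Step 12
Reactants: 21 the 2-ethoxychroman; 22 [4-(benzyloxy)phenyl]magnesium bromide (commercial THF solution)
Product: 24 hexa-O-benzyl-3,4-bis-O-(tert-butyldimethylsilyl) derivative of the target (upper flavan 2,4-trans), via arylzinc bromide 23 (not isolated)
Conditions: 22 (3 equiv), ZnBr2 (3 equiv), THF, 0 °C, then toluene; 21, TMSOTf (1.5 equiv), CH2Cl2, –78 to –40 °C
Reagents that add atoms: none
Why: Lewis-acid ionisation of the acetal gives a chromanyl oxocarbenium ion, to which the arylzinc adds (C-glycosylation-type acetal substitution); axial attack on the half-chair that has the C4 aryl group pseudo-equatorial places the new aryl group on the opposite face, which should give the 2,4-trans flavan under kinetic control at low temperature.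

Step 13
Reactants: 24 the fully protected biflavanoid
Product: 25 hexa-O-benzyl ether of the target (lower 3,4-diol free)
Conditions: Bu4NF (TBAF, 4 equiv), THF, 25 to 45 °C
Reagents that add atoms: none
Why: Fluoride-induced cleavage of both silyl ethers under non-acidic conditions, which leave the benzyl ethers and every stereocentre untouched.

Step 14
Reactants: 25 hexa-O-benzyl ether of the target
Product: 26 (2R,3R,4R)-6-[(2S,4S)-7,8-dihydroxy-2-(4-hydroxyphenyl)chroman-4-yl]-2-(4-hydroxyphenyl)chroman-3,4,7,8-tetrol (CNP0209379.1)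
Conditions: H2 (1 atm), Pd(OH)2 on carbon, THF/MeOH (1:1), 25 °C, degassed solvents
Reagents that add atoms: none
Why: Hydrogenolysis of the six aryl benzyl ethers; these cleave much faster than the cyclic benzylic C–O bonds (C2–O1 of both units, C4–OH of the lower unit), so the run is stopped at full debenzylation and no stereocentre is touched.

Compound list
1 | 2',3',4'-trihydroxyacetophenone (gallacetophenone) | CC(=O)c1ccc(O)c(O)c1O | starting material
2 | 1-[3,4-bis(benzyloxy)-2-hydroxyphenyl]ethan-1-one | CC(=O)c1ccc(OCc2ccccc2)c(OCc2ccccc2)c1O | intermediate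
3 | 1-[3,4-bis(benzyloxy)-5-bromo-2-hydroxyphenyl]ethan-1-one | CC(=O)c1cc(Br)c(OCc2ccccc2)c(OCc2ccccc2)c1O | intermediate
4 | (E)-1-[3,4-bis(benzyloxy)-5-bromo-2-hydroxyphenyl]-3-(dimethylamino)prop-2-en-1-one | CN(C)/C=C/C(=O)c1cc(Br)c(OCc2ccccc2)c(OCc2ccccc2)c1O | intermediate (not isolated)
5 | 7,8-bis(benzyloxy)-6-bromo-4H-chromen-4-one | O=c1ccoc2c(OCc3ccccc3)c(OCc3ccccc3)c(Br)cc12 | intermediate
6 | [4-(benzyloxy)phenyl]boronic acid | OB(O)c1ccc(OCc2ccccc2)cc1 | starting material
7 | (2S)-7,8-bis(benzyloxy)-2-[4-(benzyloxy)phenyl]-6-bromochroman-4-one | Brc1cc2c(c(OCc3ccccc3)c1OCc1ccccc1)O[C@H](c1ccc(OCc3ccccc3)cc1)CC2=O | intermediate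
8 | (2S,4S)-7,8-bis(benzyloxy)-2-[4-(benzyloxy)phenyl]-6-bromochroman-4-ol (2,4-cis) | Brc1cc2c(c(OCc3ccccc3)c1OCc1ccccc1)O[C@H](c1ccc(OCc3ccccc3)cc1)C[C@@H]2O | intermediate
9 | (2S)-7,8-bis(benzyloxy)-2-[4-(benzyloxy)phenyl]-6-bromo-2H-chromene | Brc1cc2c(c(OCc3ccccc3)c1OCc1ccccc1)O[C@H](c1ccc(OCc3ccccc3)cc1)C=C2 | intermediate
10 | 7,8-bis(benzyloxy)-2-[4-(benzyloxy)phenyl]-6-bromo-3-iodochroman-4-yl acetate (2,3-trans-3,4-trans; iodine anti to the C2 aryl group) | Brc1cc2c(c(OCc3ccccc3)c1OCc1ccccc1)O[C@H](c1ccc(OCc3ccccc3)cc1)[C@@H](I)[C@@H]2OC(C)=O | intermediate (not isolated)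
11 | 7,8-bis(benzyloxy)-2-[4-(benzyloxy)phenyl]-6-bromo-4-hydroxychroman-3-yl acetate (all-cis; drawn as the 3-acetate, the 4-acetate serves equally) | Brc1cc2c(c(OCc3ccccc3)c1OCc1ccccc1)O[C@H](c1ccc(OCc3ccccc3)cc1)[C@H](OC(C)=O)[C@@H]2O | intermediate (not isolated)
12 | (2R,3R,4R)-7,8-bis(benzyloxy)-2-[4-(benzyloxy)phenyl]-6-bromochroman-3,4-diol (2,3-cis-3,4-cis) | Brc1cc2c(c(OCc3ccccc3)c1OCc1ccccc1)O[C@H](c1ccc(OCc3ccccc3)cc1)[C@H](O)[C@@H]2O | intermediate
13 | 3,4-bis-O-(tert-butyldimethylsilyl) ether of 12 (all-cis; configuration unchanged) | Brc1cc2c(c(OCc3ccccc3)c1OCc1ccccc1)O[C@H](c1ccc(OCc3ccccc3)cc1)[C@H](O[Si](C)(C)C(C)(C)C)[C@@H]2O[Si](C)(C)C(C)(C)C | intermediate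
14 | 2,3,4-trihydroxybenzaldehyde | O=Cc1ccc(O)c(O)c1O | starting material
15 | 3,4-bis(benzyloxy)-2-hydroxybenzaldehyde | O=Cc1ccc(OCc2ccccc2)c(OCc2ccccc2)c1O | intermediate
16 | 6-lithio derivative of 13 | [Li]c1cc2c(c(OCc3ccccc3)c1OCc1ccccc1)O[C@H](c1ccc(OCc3ccccc3)cc1)[C@H](O[Si](C)(C)C(C)(C)C)[C@@H]2O[Si](C)(C)C(C)(C)C | intermediate (not isolated)
17 | sodium 2,3-bis(benzyloxy)-6-formylphenolate | [Na+].[O-]c1c(C=O)ccc(OCc2ccccc2)c1OCc1ccccc1 | intermediate (not isolated)
18 | [3,4-bis(benzyloxy)-2-hydroxyphenyl][7,8-bis(benzyloxy)-2-(4-benzyloxyphenyl)-3,4-bis(tert-butyldimethylsilyloxy)chroman-6-yl]methanol (lower unit as in 12; carbinol epimers) | OC(c1ccc(OCc2ccccc2)c(OCc2ccccc2)c1O)c1cc2c(c(OCc3ccccc3)c1OCc1ccccc1)O[C@H](c1ccc(OCc3ccccc3)cc1)[C@H](O[Si](C)(C)C(C)(C)C)[C@@H]2O[Si](C)(C)C(C)(C)C | intermediate (key-step precursor)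
19 | ethyl vinyl ether | C=COCC | starting material
20 | (E)-o-quinone methide of 18: 2,3-bis(benzyloxy)-6-[(lower-unit C6 aryl)methylidene]cyclohexa-2,4-dien-1-one | O=C1C(OCc2ccccc2)=C(OCc2ccccc2)C=C/C1=C\c1cc2c(c(OCc3ccccc3)c1OCc1ccccc1)O[C@H](c1ccc(OCc3ccccc3)cc1)[C@H](O[Si](C)(C)C(C)(C)C)[C@@H]2O[Si](C)(C)C(C)(C)C | intermediate (not isolated)
21 | 7,8-bis(benzyloxy)-2-ethoxy-4-[lower-unit chroman-6-yl]chroman (C4 as in the target; 2,4-cis acetal drawn, the C2 epimer serves equally) | CCO[C@H]1C[C@@H](c2cc3c(c(OCc4ccccc4)c2OCc2ccccc2)O[C@H](c2ccc(OCc4ccccc4)cc2)[C@H](O[Si](C)(C)C(C)(C)C)[C@@H]3O[Si](C)(C)C(C)(C)C)c2ccc(OCc3ccccc3)c(OCc3ccccc3)c2O1 | intermediate (key-step product)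
22 | [4-(benzyloxy)phenyl]magnesium bromide | Br[Mg]c1ccc(OCc2ccccc2)cc1 | starting material
23 | [4-(benzyloxy)phenyl]zinc bromide | Br[Zn]c1ccc(OCc2ccccc2)cc1 | intermediate (not isolated)
24 | hexa-O-benzyl-3,4-bis-O-(tert-butyldimethylsilyl) derivative of the target (upper flavan 2,4-trans) | c1ccccc1COc1ccc([C@@H]2C[C@@H](c3cc4c(c(OCc5ccccc5)c3OCc3ccccc3)O[C@H](c3ccc(OCc5ccccc5)cc3)[C@H](O[Si](C)(C)C(C)(C)C)[C@@H]4O[Si](C)(C)C(C)(C)C)c3ccc(OCc4ccccc4)c(OCc4ccccc4)c3O2)cc1 | intermediate
25 | hexa-O-benzyl ether of the target (lower 3,4-diol free) | c1ccccc1COc1ccc([C@@H]2C[C@@H](c3cc4c(c(OCc5ccccc5)c3OCc3ccccc3)O[C@H](c3ccc(OCc5ccccc5)cc3)[C@H](O)[C@@H]4O)c3ccc(OCc4ccccc4)c(OCc4ccccc4)c3O2)cc1 | intermediate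
26 | (2R,3R,4R)-6-[(2S,4S)-7,8-dihydroxy-2-(4-hydroxyphenyl)chroman-4-yl]-2-(4-hydroxyphenyl)chroman-3,4,7,8-tetrol (CNP0209379.1) | Oc1ccc([C@@H]2C[C@@H](c3cc4c(c(O)c3O)O[C@H](c3ccc(O)cc3)[C@H](O)[C@@H]4O)c3ccc(O)c(O)c3O2)cc1 | target

Total step count: 14. Longest linear sequence: 13 steps (steps 1–8 and 10–14); step 9 is a one-step branch.

Steps most likely to fail

Step 11. Facial discrimination at the methide carbon may be poor, because the vinyl ether offers the phosphate no second binding point and the methide carbon carries a bulky ortho-benzyloxy aryl group. A background reaction through the free cation would add material epimeric at C4, and some enol ether may be diverted into reversible acetal formation with the free hydroxyls. The fallback replaces catalyst control by auxiliary control. It sets out from 18: the quinone methide is generated with an achiral acid (diphenyl hydrogen phosphate, 5 mol%, toluene, 0 °C) in the presence of the enantiopure enol ether trans-2-phenylcyclohexyl vinyl ether F1, of the handedness required to set C4 as in the target. F1 is made from commercial trans-2-phenylcyclohexanol, vinyl acetate, [IrCl(cod)]2 and Na2CO3. Diastereoselective [4+2] addition of o-quinone methides to chiral enol ethers of this kind is known and should give the auxiliary acetal F2; its C4 epimers are diastereomers and can be separated in any case. F2 is ionised under the conditions of step 12 (TMSOTf, 23) and so comes back to the route at 24.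

Step 7. Silver-assisted ionisation at C3 may be diverted by the anti-periplanar C2 aryl group (1,2-aryl shift), the doubly activated C2–H bond may be oxidised, an electron-rich arene may be iodinated, and face selectivity in iodonium formation may be incomplete. The fallback closes the second C–O bond under basic, non-ionising conditions. It sets out from 9: NBS in aqueous THF at 0 °C should give the trans-bromohydrin F3 (bromine anti to the C2 aryl group, C4 hydroxyl on the aryl face). Cs2CO3 under CO2 (1 atm) in DMF should convert the C4 alkoxide into the caesium carbonate monoester F4 (not isolated), whose carbonate oxygen displaces bromide at C3 intramolecularly with inversion to give the cis-fused cyclic carbonate F5 on the aryl face. K2CO3 in MeOH then releases the diol, and the route is rejoined at 12.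

Step 12. Kinetic 2,4-trans control may be lost, either by attack on the wrong face or by re-ionisation of the new C2–O1 bond, which would drain the product toward the more stable 2,4-cis flavan. The oxocarbenium ion may also lose a C3 proton to a 4H-chromene, and the Lewis acid may attack the benzylic silyl ether of the lower unit. The fallback replaces ionic arylation by a stereospecific ring closure. It sets out from 21: mild hydrolysis (PPTS, acetone/H2O, 40 °C) gives the lactol F6. Grignard reagent 22 (3.5 equiv, THF, 0 °C) adds to its open hydroxy-aldehyde form to give the phenol–carbinol F7 as a mixture of carbinol epimers. MnO2 (CH2Cl2, 25 °C) oxidises the benzylic carbinol to the ketone F8. Corey–Bakshi–Shibata reduction (BH3·SMe2, the oxazaborolidine antipode that gives the epimer drawn) sets the carbinol centre of the (R)-carbinol F9 under reagent control. Mitsunobu etherification of F9 by the phenol (PPh3, DIAD, THF, 0 °C) closes ring C with inversion and returns to the route at 24.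

Further compounds
F1 | step 11 | trans-2-phenylcyclohexyl vinyl ether (one enantiomer; the SMILES of F1 and F2 omit the configuration of the auxiliary) | C=COC1CCCCC1c1ccccc1
F2 | step 11 | 2-(trans-2-phenylcyclohexyloxy) analogue of 21 (auxiliary acetal; C4 as in the target, 2,4-cis drawn) | [C@H]1(OC2CCCCC2c2ccccc2)C[C@@H](c2cc3c(c(OCc4ccccc4)c2OCc2ccccc2)O[C@H](c2ccc(OCc4ccccc4)cc2)[C@H](O[Si](C)(C)C(C)(C)C)[C@@H]3O[Si](C)(C)C(C)(C)C)c2ccc(OCc3ccccc3)c(OCc3ccccc3)c2O1
F3 | step 7 | 7,8-bis(benzyloxy)-2-[4-(benzyloxy)phenyl]-3,6-dibromochroman-4-ol (2,3-trans-3,4-trans bromohydrin) | Brc1cc2c(c(OCc3ccccc3)c1OCc1ccccc1)O[C@H](c1ccc(OCc3ccccc3)cc1)[C@@H](Br)[C@@H]2O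
F4 | step 7 | caesium carbonate monoester of F3 at O-4 (formed in the flask) | Brc1cc2c(c(OCc3ccccc3)c1OCc1ccccc1)O[C@H](c1ccc(OCc3ccccc3)cc1)[C@@H](Br)[C@@H]2OC(=O)[O-].[Cs+]
F5 | step 7 | cis-fused 3,4-cyclic carbonate of 12 | Brc1cc2c(c(OCc3ccccc3)c1OCc1ccccc1)O[C@H](c1ccc(OCc3ccccc3)cc1)[C@@H]1OC(=O)O[C@H]21
F6 | step 12 | 2-hydroxy analogue of 21 (lactol; anomers) | OC1C[C@@H](c2cc3c(c(OCc4ccccc4)c2OCc2ccccc2)O[C@H](c2ccc(OCc4ccccc4)cc2)[C@H](O[Si](C)(C)C(C)(C)C)[C@@H]3O[Si](C)(C)C(C)(C)C)c2ccc(OCc3ccccc3)c(OCc3ccccc3)c2O1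
F7 | step 12 | 1-(4-benzyloxyphenyl)-3-[3,4-bis(benzyloxy)-2-hydroxyphenyl]-3-(lower-unit chroman-6-yl)propan-1-ol (carbinol epimers) | OC(c1ccc(OCc2ccccc2)cc1)C[C@@H](c2cc3c(c(OCc4ccccc4)c2OCc2ccccc2)O[C@H](c2ccc(OCc4ccccc4)cc2)[C@H](O[Si](C)(C)C(C)(C)C)[C@@H]3O[Si](C)(C)C(C)(C)C)c2ccc(OCc3ccccc3)c(OCc3ccccc3)c2O
F8 | step 12 | 1-(4-benzyloxyphenyl)-3-[3,4-bis(benzyloxy)-2-hydroxyphenyl]-3-(lower-unit chroman-6-yl)propan-1-one | O=C(c1ccc(OCc2ccccc2)cc1)C[C@@H](c2cc3c(c(OCc4ccccc4)c2OCc2ccccc2)O[C@H](c2ccc(OCc4ccccc4)cc2)[C@H](O[Si](C)(C)C(C)(C)C)[C@@H]3O[Si](C)(C)C(C)(C)C)c2ccc(OCc3ccccc3)c(OCc3ccccc3)c2O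
F9 | step 12 | (1R)-carbinol corresponding to F8 (the epimer that Mitsunobu closure inverts to the C2 configuration of 24) | O[C@@H](c1ccc(OCc2ccccc2)cc1)C[C@@H](c2cc3c(c(OCc4ccccc4)c2OCc2ccccc2)O[C@H](c2ccc(OCc4ccccc4)cc2)[C@H](O[Si](C)(C)C(C)(C)C)[C@@H]3O[Si](C)(C)C(C)(C)C)c2ccc(OCc3ccccc3)c(OCc3ccccc3)c2O
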